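The earlier runs and the new flask were computed for substances that don't exist; scatter was added.

- Count turnovers: I take it that each pass of the catalyst ends either in target or in capture, and that a capture costs one catalyst and one capture agent. My rule, at one temperature and one substrate charge, is that target equals ρ times the natural logarithm of capture agent charged over capture agent left. ρ, the turnover yield (a selectivity factor), is the fraction of the substrate charged that becomes target while the capture agent falls by a factor e.

| flask | substrate | capture agent | free catalyst | temperature | remark | time |
|---|---|---|---|---|---|---|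
| oak | 0.42 M | 0.059 M | 21 mM | 87 °C | run made earlier |  |
| alder | 0.42 M | 0.092 M | 21 mM | 102 °C | run made earlier |  |
| birch | 0.42 M | 0.042 M | 42 mM | 87 °C | run made earlier |  |
| north-west | 0.42 M | 0.0420 M | 21 mM | 90 °C |  | 30 min |
| south | 0.42 M | 0.0420 M | 21 mM | 98 °C |  | 30 min |

| run | time / min | target / % |
|---|---|---|
| oak | 3.00 | 1.0 |
| oak | 10.0 | 3.8 |
| oak | 15.0 | 4.9 |
| oak | 25.0 | 6.2 |
| oak | 40.0 | 7.5 |
| alder | 1.50 | 1.5 |
| alder | 3.00 | 2.7 |
| alder | 6.00 | 5.3 |
| alder | 12.0 | 6.8 |
| alder | 20.0 | 7.8 |
| birch | 3.00 | 2.5 |
| birch | 5.00 | 4.7 |
| birch | 10.0 | 8.6 |
| birch | 20.0 | 15.3 |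
| birch | 40.0 | 23.9 |

(readings scatter by 0.3 percentage points)

* which of the two there is more of at the end, north-west (trapped intermediate / target)
* which of the two there is more of at the end, south (trapped intermediate / target)
* final target, as a percentage of the substrate charged, in north-west
* final target, as a percentage of the substrate charged, in south

- the earlier runs were read with a standard deviation of 0.3 percentage points

- First way, oak: the gains over equal times are 2.4 points, then 1.3 points. Continued as a shrinking series, they reach a ceiling of 9.04%. Once the catalyst is captured, the capture agent left in oak is 64.4% of its charge, so ρ reads 20.5%.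
- Second way, birch: the two charges are equal, so the catalyst left tracks the capture agent left. The rate falls to 49.3% of its early value while about 14 points of target forms, so ρ reads 19.9%.
- Oak's stall and birch's rate fall come from different runs, and their two values lie close, so I take their mean, 20.2%, at 87 °C.
- Alder's last reading, taken as its ceiling although alder was still rising, gives 30.1% at 102 °C. Interpolating the logarithm gives the turnover yield at 90 °C, target per factor e of capture agent, as 21.9%, and 27.1% at 98 °C.
- Your ceilings are then 15.2% for north-west and 18.8% for south.
- Birch's readings at 20.0 min and 40.0 min average 19.6%, my rough stand-in for its level at 30 min, with twice the catalyst of north-west. Halving that and scaling by ρ, I commit to 10.6% for north-west and 13.1% for south, and the south figure is the rougher one.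
- Both my figures stand above the 5.00% of the substrate charged that the catalyst can hold trapped, so I expect more target than trapped intermediate in each flask.
- The forecast names target for north-west and target for south, with 10% (8.5% to 11.5%) and 14.5% (12% to 16.5%) of target in those flasks, the trapped intermediate “capped at 5% by the catalyst”. Its north-west is lower than mine and its south is higher than mine.
- North-west gives 10.5% of target and south 14.8%, against 3.98% and 4.31% of trapped intermediate.

    catalyst intermediate + capture agent → trapped intermediate (k = 0.150 L mol⁻¹ s⁻¹, Ea = 64.0 kJ mol⁻¹)
    catalyst intermediate → free catalyst + target (k = 0.0130 s⁻¹, Ea = 98.0 kJ mol⁻¹)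
    substrate + free catalyst ⇌ catalyst intermediate (K = 29.0 L mol⁻¹, k = 0.0110 L mol⁻¹ s⁻¹, Ea = 61.0 kJ mol⁻¹, ΔH = 21.0 kJ mol⁻¹)
    (constants at 90 °C)

- North-west ended with 60% of its capture agent left, which ρ turns into 11.2% of target. A neighbour of south charged with 0.025 M of capture agent ended with 44% left, which ρ at 98 °C turns into 22.2%, and that neighbour holds 21.8% of target.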